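## Structural features

Gnetofuran A is a stilbenoid–neolignan hybrid built on a 2,3-dihydrobenzofuran. Ring A is the fused benzene ring; it carries a methoxy group at C7 and, at C5, an E-ethene bridge to the resorcinol ring C. The guaiacyl ring B sits on C2 and a hydroxymethyl group on C3. The only stereocentres are the adjacent C2 (R) and C3 (S), trans on the five-membered ring; C2 is benzylic to ring B and bound to O1, C3 is benzylic to ring A. The fragile elements are the C2–O1 bond (a para-hydroxybenzyl aryl ether that can ionise under acid or open to a quinone methide), the electron-rich E-stilbene with its free resorcinol, and three free phenols, so the last unmasking must be mild and non-reductive. The real difficulty is to fix the absolute and relative configuration at C2 and C3 and to keep it while the tetrasubstituted ring A is assembled and elaborated. Two features are exploited: the C2–C3 bond joins an arylacetic α-carbon to an aryl carbinol carbon (an aldol pattern), and C7a lies para to C5, so a carbonyl group at C5 can stabilise negative charge arriving at C7a. A fluoride at C7a can therefore be displaced by the C2 oxygen, closing O1–C7a without touching either stereocentre.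

## Logic of the disconnections

25 ⇒ 24. Only protecting-group bonds are cut: three aryl O–CH2OMe acetal bonds and the O–CPh3 bond. All four oxygens must be masked through the base-mediated steps, and one acid treatment should release them together. The demand is an acid mild enough to leave C2–O1 and the stilbene intact.

24 ⇒ 19 + 23. The C=C bond between ring A and ring C is cut. This is the most convergent cut: it removes ring C as a separate piece and turns the C5 carbon into an aldehyde. The forward olefination must be E-selective; no epimerisable centre lies next to the reacting carbonyl.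

23 ⇒ 22 ⇒ 21 ⇒ 20. The benzylic C–P bond, then the C–Br bond, then the two phenolic O–CH2 bonds are cut. This reduces fragment C to a commercial triol. The forward alkylation must distinguish the phenols from the benzylic alcohol.

19 ⇒ 18 ⇒ 17. No skeletal bond is cut; the oxidation level of the C5 carbon is changed from aldehyde back to ester. The ester is needed because it survives enolate chemistry and activates C7a. The forward reduction and oxidation must spare the acetal and trityl ethers.

17 ⇒ 16. The O1–C7a bond is cut. The heterocycle becomes an acyclic syn-1,3-diol monoether whose two centres form an aldol pattern, and the ring closure itself creates no stereocentre. The forward step needs activation of C7a (para ester), a leaving group (fluoride) and one free oxygen only. The protecting pattern of 16 was examined and kept: a trityl ether cannot migrate to the neighbouring alkoxide as a silyl ether could, and the acetal on ring B is inert to alkoxide and fluoride.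

16 ⇒ 15 ⇒ 14. The O–CPh3 bond is cut, then the primary alcohol is traced to the acyl carbon bound to the auxiliary nitrogen. The forward hydride must cleave the imide and spare the aryl methyl ester, which argues for a borohydride in aqueous THF and not a stronger lithium reagent; the tritylation must take the primary hydroxyl only.

14 ⇒ 9 + 11 (through 12 and 13). The C2–C3 bond is cut. Both stereocentres are set in one auxiliary-controlled event from two achiral arenes. The forward step needs a Z-enolate and clean facial control; the R auxiliary delivers the (2R,3R) syn adduct that maps onto (2R,3S) in the ring.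

9 ⇒ 6 + 7 (through 8), and 11 ⇒ 10. The imide N–C(O) bond and the phenolic O–CH2 bond are cut, leading to an arylacetic acid, the commercial auxiliary and a commercial aldehyde.

6 ⇒ 5 ⇒ 4. The bond between ring A and the acetic acid CH2 is cut, after the acid is masked as a tert-butyl ester. A cross-coupling of the aryl bromide with a zinc ester enolate makes this bond in one step, and the tert-butyl ester is cleaved by acid beside the methyl ester.

4 ⇒ 3 ⇒ 1 (through 2). The O–CH3 bond and then the ring A C5–O bond are cut, the latter back to a C–H bond. The forward C–H functionalisation must select the one ring hydrogen that is ortho to fluorine and not flanked by a large group.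

## Other disconnections considered

Alternative 1: The cut is C3–C3a, made by a 1,2-shift of the ring A carbon inside an enantiopure flavanone, (2R)-6-bromo-8-methoxy-2-[3-methoxy-4-(pivaloyloxy)phenyl]chroman-4-one A1.
- Forward step: with PhI(OAc)2, HC(OMe)3 and H2SO4 the ketone would form its enol ether, trivalent iodine would add to the former CH2 carbon anti to the C2 aryl group, and the ring A carbon would migrate from the acetalised carbonyl carbon to that carbon as PhI leaves. The pyranone contracts and the old carbonyl carbon ends as the C3 methyl ester of the trans product A2.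
- In favour: only C2 has to be introduced by asymmetric synthesis; C3 follows from substrate control. The C5 bromide of A2 allows a Heck or Suzuki installation of the styryl arm with no redox adjustment. Ring A comes from a simple acetophenone.
- Against: A1 can racemise at C2 by reversible retro-oxa-Michael ring opening, and the key step runs in strong acid. Ring B is electron-rich and could migrate from C2 to C3 instead, which would erase C2; the pivalate is there to damp this. The ester of A2 is β to the aryloxy oxygen, so base could open the ring by elimination.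
- Comparison: on step count this alternative is probably the better (no auxiliary steps, no late redox); on convergency it is the equal. On stereochemical security the chosen plan is better, because both centres are set together under auxiliary control and never again sit at a reacting site. Mechanistically the chosen closure is a polar addition–elimination with one possible course, whereas the ring contraction is a cationic rearrangement with two competing migrating groups.

Alternative 2: The cuts are C3–C3a and the C–O bond of the hydroxymethyl group, traced to the chiral allyl aryl ether 2-[3-iodo-5-methoxy-4-[[(1R)-1-[3-methoxy-4-(methoxymethoxy)phenyl]prop-2-en-1-yl]oxy]phenyl]-1,3-dioxolane A3.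
- Forward step: Bu3SnH and Et3B under O2 would generate the aryl radical, which adds 5-exo to the vinyl group. The primary radical is trapped by O2 to the hydroperoxide A4, which PPh3 reduces to the alcohol A5.
- In favour: one step forms the ring, the C3 centre and the C–O bond, which is more construction per step than the chosen key step. A3 could come from a catalytic asymmetric allylic etherification, with no stoichiometric auxiliary. The acetal at C5 gives the aldehyde by hydrolysis alone. On these three points it is the better plan.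
- Against: the trans preference rests on a chair-like transition state with a single substituent, a kinetic bias that is not assured. A 1,5-hydrogen shift from the benzylic, allylic C–H to the aryl radical would scramble C2. Capture of either radical by the tin hydride before cyclisation or oxygenation competes. The secondary benzylic ether on an electron-rich ring can ionise, and the nucleophile for its synthesis is a doubly ortho-substituted phenol.
- Comparison: the alternative is shorter and equal in convergency. The chosen plan is stronger in stereocontrol, since C3 is set by reagent control and not by a modest substrate bias, and it avoids a tin-mediated radical chain that must be balanced against oxygen.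

Alternative 3: The cut is O1–C2, traced to the bis-phenol methyl 3-[(2S)-1-[tert-butyl(dimethyl)silyl]oxy-3-(4-hydroxy-3-methoxyphenyl)propan-2-yl]-4-hydroxy-5-methoxybenzoate A6.
- Forward step: Ag2O would oxidise the 4-hydroxy-3-methoxybenzyl unit to the para-quinone methide A7, and the ring A phenol would add to its exocyclic carbon, closing the ring to A8 with the aryl group trans to the C3 substituent.
- In favour: it follows the likely biosynthesis. Ring B needs no protecting group, which is better than the chosen plan. No leaving group or activating group on ring A is required, so the C5 substituent is free to choose. Only one centre has to be made by asymmetric synthesis, by an auxiliary alkylation that is the equal of the aldol in reliability.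
- Against: the single preset centre C3 is benzylic and sits next to the quinone methide, so tautomerisation of A7 to the C2=C3 alkene would erase it. Silver oxide oxidation of a guaiacyl unit with a free ortho position can also lead to radical coupling. C2 is set only by substrate control.
- Comparison: the step count is about equal and the protecting-group economy is better. The chosen plan is safer on configuration, because its ring closure cannot touch C2 or C3, and safer mechanistically, because it has no oxidised intermediate with alternative outlets.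

Key step: step 10

Assumption: salts formed by simple deprotonation and consumed at once (the potassium alkoxide of 16, the carbanion of 23, phenoxides) are treated as reactive forms of the numbered compounds; covalent species made by a separate reagent and carried into a second operation in the same flask are numbered as intermediates.

## Route

Step 1
Reactants: 1 methyl 3-bromo-4-fluorobenzoate
Product: 3 methyl 3-bromo-4-fluoro-5-hydroxybenzoate, via aryl pinacol boronate 2 (not isolated)
Conditions: B2pin2, [Ir(OMe)(cod)]2 (1.5 mol %), dtbpy (3 mol %), THF, 70 °C; then KHSO5 (as 2KHSO5·KHSO4·K2SO4), acetone–H2O, 0 °C to rt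
Reagents that add atoms: bis(pinacolato)diboron, CC1(C)OB(OC1(C)C)B1OC(C)(C)C(C)(C)O1 (boryl group of 2 only); potassium peroxymonosulfate KHSO5, [K+].[O-]S(=O)(=O)OO (phenol oxygen of 3)
Why: Iridium-catalysed C–H borylation is sterically governed, and C5–H is the only ring hydrogen not flanked by bromine or the ester, while its position ortho to fluorine also favours it electronically; oxidation of the C–B bond in the same flask should give the phenol with the ester and bromide untouched.

Step 2
Reactants: 3 methyl 3-bromo-4-fluoro-5-hydroxybenzoate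
Product: 4 methyl 3-bromo-4-fluoro-5-methoxybenzoate
Conditions: MeI, K2CO3, acetone, 50 °C
Reagents that add atoms: iodomethane, CI
Why: Williamson O-methylation of an acidic phenol; carbonate in acetone is too mild for substitution of the fluoride by the phenoxide.

Step 3
Reactants: 4 methyl 3-bromo-4-fluoro-5-methoxybenzoate
Product: 5 methyl 3-[2-(tert-butoxy)-2-oxoethyl]-4-fluoro-5-methoxybenzoate
Conditions: BrZnCH2CO2t-Bu (from BrCH2CO2t-Bu, Zn, Me3SiCl, THF), Pd(dba)2 (2 mol %), P(t-Bu)3 (2 mol %), THF, rt to 40 °C
Reagents that add atoms: tert-butyl 2-(bromozincio)acetate, CC(C)(C)OC(=O)C[Zn]Br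
Why: Negishi-type coupling of a Reformatsky reagent (α-arylation of a zinc ester enolate) at zerovalent palladium; the zinc enolate is mild enough to leave the methyl ester and the activated fluoride alone.

Step 4
Reactants: 5 methyl 3-[2-(tert-butoxy)-2-oxoethyl]-4-fluoro-5-methoxybenzoate
Product: 6 2-[2-fluoro-3-methoxy-5-(methoxycarbonyl)phenyl]acetic acid
Conditions: CF3CO2H, CH2Cl2, rt
Reagents that add atoms: none
Why: Acidolysis of the tert-butyl ester through the tert-butyl cation, which leaves the methyl benzoate intact.

Step 5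
Reactants: 6 2-[2-fluoro-3-methoxy-5-(methoxycarbonyl)phenyl]acetic acid; 7 (4R)-4-benzyl-1,3-oxazolidin-2-one
Product: 9 methyl 3-[2-[(4R)-4-benzyl-2-oxo-1,3-oxazolidin-3-yl]-2-oxoethyl]-4-fluoro-5-methoxybenzoate, via mixed pivalic anhydride 8 (not isolated)
Conditions: t-BuCOCl, Et3N, THF, −20 °C; then 7, LiCl, −20 °C to rt
Reagents that add atoms: pivaloyl chloride, CC(C)(C)C(=O)Cl (pivaloyl group of 8 only; none of its atoms remain in 9)
Why: N-acylation of the oxazolidinone through a mixed anhydride under LiCl/Et3N activation, which avoids a strong base next to the acidic arylacetyl CH2.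

Step 6
Reactants: 10 vanillin
Product: 11 3-methoxy-4-(methoxymethoxy)benzaldehyde
Conditions: MeOCH2Cl, i-Pr2NEt, CH2Cl2, 0 °C to rt
Reagents that add atoms: chloromethyl methyl ether, COCCl
Why: O-alkylation of the phenol to an acetal that is stable to boron enolates, hydride, amide base and fluoride.

Step 7
Reactants: 9 methyl 3-[2-[(4R)-4-benzyl-2-oxo-1,3-oxazolidin-3-yl]-2-oxoethyl]-4-fluoro-5-methoxybenzoate; 11 3-methoxy-4-(methoxymethoxy)benzaldehyde
Product: 14 methyl 3-[(2R,3R)-1-[(4R)-4-benzyl-2-oxo-1,3-oxazolidin-3-yl]-3-hydroxy-3-[3-methoxy-4-(methoxymethoxy)phenyl]-1-oxopropan-2-yl]-4-fluoro-5-methoxybenzoate, via Z dibutylboron enolate 12 (not isolated), via dibutylboron aldolate 13 (not isolated)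
Conditions: Bu2BOTf, i-Pr2NEt, CH2Cl2, −78 to 0 °C; 11, −78 to 0 °C; then pH 7 buffer, MeOH, 30 % H2O2, 0 °C
Reagents that add atoms: dibutylboron triflate, CCCCB(CCCC)OS(=O)(=O)C(F)(F)F (boron group of 12 and 13 only; none of its atoms remain in 14)
Why: Evans syn-aldol reaction: soft enolisation gives the Z-boron enolate, and a closed chair transition state with the auxiliary carbonyl turned away lets the aldehyde approach the enolate face opposite the benzyl group. The R auxiliary should therefore set both new centres as (2R,3R), the syn adduct that corresponds to C3 (S) and C2 (R) of the target.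

Step 8
Reactants: 14 methyl 3-[(2R,3R)-1-[(4R)-4-benzyl-2-oxo-1,3-oxazolidin-3-yl]-3-hydroxy-3-[3-methoxy-4-(methoxymethoxy)phenyl]-1-oxopropan-2-yl]-4-fluoro-5-methoxybenzoate
Product: 15 methyl 3-[(1R,2S)-1,3-dihydroxy-1-[3-methoxy-4-(methoxymethoxy)phenyl]propan-2-yl]-4-fluoro-5-methoxybenzoate
Conditions: NaBH4, THF–H2O (4:1), 0 °C to rt
Reagents that add atoms: none
Why: Reductive cleavage of the N-acyl oxazolidinone at its activated exocyclic carbonyl; NaBH4 in aqueous THF is chosen over LiBH4 because it does not reduce an aryl methyl ester at this temperature, and the auxiliary 7 should be recovered.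

Step 9
Reactants: 15 methyl 3-[(1R,2S)-1,3-dihydroxy-1-[3-methoxy-4-(methoxymethoxy)phenyl]propan-2-yl]-4-fluoro-5-methoxybenzoate
Product: 16 methyl 4-fluoro-3-[(1R,2S)-1-hydroxy-1-[3-methoxy-4-(methoxymethoxy)phenyl]-3-(trityloxy)propan-2-yl]-5-methoxybenzoate
Conditions: Ph3CCl, Et3N, DMAP (cat.), CH2Cl2, rt
Reagents that add atoms: trityl chloride, ClC(c1ccccc1)(c1ccccc1)c1ccccc1
Why: Tritylation is strongly selective for the primary hydroxyl on steric grounds, so the hindered secondary benzylic hydroxyl stays free.

Step 10
Reactants: 16 methyl 4-fluoro-3-[(1R,2S)-1-hydroxy-1-[3-methoxy-4-(methoxymethoxy)phenyl]-3-(trityloxy)propan-2-yl]-5-methoxybenzoate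
Product: 17 methyl (2R,3S)-7-methoxy-2-[3-methoxy-4-(methoxymethoxy)phenyl]-3-(trityloxymethyl)-2,3-dihydro-1-benzofuran-5-carboxylate
Conditions: KN(SiMe3)2 (1.1 equiv), THF, 0 °C to rt
Reagents that add atoms: none
Why: The amide base converts the secondary alcohol into its potassium alkoxide, which adds to the fluorine-bearing carbon C7a; the resulting cyclohexadienyl anion is stabilised by delocalisation into the para ester at C5, and loss of fluoride restores the arene (addition–elimination). The closest known reaction type is the intramolecular SNAr etherification of an alkoxide onto an aryl fluoride activated by a para acceptor, used to make dihydrobenzofurans and chromans. The five-membered ring O1–C2–C3–C3a–C7a closes in a 5-exo fashion at the ipso carbon. No stereocentre is created: the oxygen acts as nucleophile, no bond at C2 or C3 is broken, and the syn relationship of the open chain becomes the 2,3-trans relationship of the ring with (2R,3S) retained. The step needs selectivity between two oxygens that could both reach C7a; the trityl ether caps the primary oxygen and cannot migrate to the alkoxide. It also needs the ester to survive, which the non-nucleophilic base and the meta position of the ester relative to the side chain should ensure. There is only one fluoride, so no regiochemical question arises.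

Step 11
Reactants: 17 methyl (2R,3S)-7-methoxy-2-[3-methoxy-4-(methoxymethoxy)phenyl]-3-(trityloxymethyl)-2,3-dihydro-1-benzofuran-5-carboxylate
Product: 18 [(2R,3S)-7-methoxy-2-[3-methoxy-4-(methoxymethoxy)phenyl]-3-(trityloxymethyl)-2,3-dihydro-1-benzofuran-5-yl]methanol
Conditions: i-Bu2AlH (2.5 equiv), CH2Cl2, −78 to 0 °C; aq. KNaC4H4O6
Reagents that add atoms: none
Why: Hydride reduction of the aryl ester to the benzylic alcohol; acetal, trityl ether and the ring ether are inert to the aluminium hydride.

Step 12
Reactants: 18 [(2R,3S)-7-methoxy-2-[3-methoxy-4-(methoxymethoxy)phenyl]-3-(trityloxymethyl)-2,3-dihydro-1-benzofuran-5-yl]methanol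
Product: 19 (2R,3S)-7-methoxy-2-[3-methoxy-4-(methoxymethoxy)phenyl]-3-(trityloxymethyl)-2,3-dihydro-1-benzofuran-5-carbaldehyde
Conditions: activated MnO2 (excess), CH2Cl2, rt
Reagents that add atoms: none
Why: Heterogeneous oxidation selective for benzylic alcohols; it stops at the aldehyde and is neutral, so the acid-labile groups and both centres are safe.

Step 13
Reactants: 20 3,5-dihydroxybenzyl alcohol
Product: 21 [3,5-bis(methoxymethoxy)phenyl]methanol
Conditions: MeOCH2Cl (2.2 equiv), K2CO3, acetone, 0 °C to rt
Reagents that add atoms: chloromethyl methyl ether, COCCl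
Why: Carbonate ionises only the phenols, so O-alkylation should take place at the two phenoxides and leave the benzylic alcohol free, as in the usual phenol-selective alkylations of this triol.

Step 14
Reactants: 21 [3,5-bis(methoxymethoxy)phenyl]methanol
Product: 22 1-(bromomethyl)-3,5-bis(methoxymethoxy)benzene
Conditions: CBr4, PPh3, CH2Cl2, 0 °C
Reagents that add atoms: carbon tetrabromide, BrC(Br)(Br)Br
Why: Appel bromination through an alkoxyphosphonium salt under neutral conditions that the acetals tolerate.

Step 15
Reactants: 22 1-(bromomethyl)-3,5-bis(methoxymethoxy)benzene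
Product: 23 diethyl {[3,5-bis(methoxymethoxy)phenyl]methyl}phosphonate
Conditions: P(OEt)3 (neat), 130 °C
Reagents that add atoms: triethyl phosphite, CCOP(OCC)OCC
Why: Michaelis–Arbuzov reaction of a reactive benzylic bromide, with bromoethane distilling off.

Step 16
Reactants: 19 (2R,3S)-7-methoxy-2-[3-methoxy-4-(methoxymethoxy)phenyl]-3-(trityloxymethyl)-2,3-dihydro-1-benzofuran-5-carbaldehyde; 23 diethyl {[3,5-bis(methoxymethoxy)phenyl]methyl}phosphonate
Product: 24 (2R,3S)-5-[(E)-2-[3,5-bis(methoxymethoxy)phenyl]ethenyl]-7-methoxy-2-[3-methoxy-4-(methoxymethoxy)phenyl]-3-(trityloxymethyl)-2,3-dihydro-1-benzofuran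
Conditions: 23, KOt-Bu, THF, 0 °C; then 19, 0 °C to rt
Reagents that add atoms: none
Why: Horner–Wadsworth–Emmons olefination of an aromatic aldehyde with a benzylic phosphonate carbanion, which should give the E-stilbene through the more stable anti adduct; neither ring stereocentre is acidic enough to be affected by the base.

Step 17
Reactants: 24 (2R,3S)-5-[(E)-2-[3,5-bis(methoxymethoxy)phenyl]ethenyl]-7-methoxy-2-[3-methoxy-4-(methoxymethoxy)phenyl]-3-(trityloxymethyl)-2,3-dihydro-1-benzofuran
Product: 25 gnetofuran A, 5-[(E)-2-[(2R,3S)-2-(4-hydroxy-3-methoxyphenyl)-3-(hydroxymethyl)-7-methoxy-2,3-dihydro-1-benzofuran-5-yl]ethenyl]benzene-1,3-diol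
Conditions: aq. HCl (3 M), MeOH–THF (1:1), rt to 40 °C, under N2, in the dark
Reagents that add atoms: none
Why: Acid-catalysed acetal exchange removes the three methoxymethyl groups and solvolysis removes the trityl ether in one operation; should C2–O1 ionise reversibly, reclosure next to the fixed C3 centre favours the trans ring again.

## Compound list

1 | methyl 3-bromo-4-fluorobenzoate | COC(=O)c1ccc(F)c(Br)c1 | starting material
2 | methyl 3-bromo-4-fluoro-5-(4,4,5,5-tetramethyl-1,3,2-dioxaborolan-2-yl)benzoate | COC(=O)c1cc(Br)c(F)c(B2OC(C)(C)C(C)(C)O2)c1 | intermediate (not isolated)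
3 | methyl 3-bromo-4-fluoro-5-hydroxybenzoate | COC(=O)c1cc(O)c(F)c(Br)c1 | intermediate
4 | methyl 3-bromo-4-fluoro-5-methoxybenzoate | COC(=O)c1cc(OC)c(F)c(Br)c1 | intermediate
5 | methyl 3-[2-(tert-butoxy)-2-oxoethyl]-4-fluoro-5-methoxybenzoate | COC(=O)c1cc(OC)c(F)c(CC(=O)OC(C)(C)C)c1 | intermediate
6 | 2-[2-fluoro-3-methoxy-5-(methoxycarbonyl)phenyl]acetic acid | COC(=O)c1cc(OC)c(F)c(CC(=O)O)c1 | intermediate
7 | (4R)-4-benzyl-1,3-oxazolidin-2-one | O=C1N[C@H](Cc2ccccc2)CO1 | starting material
8 | 2-[2-fluoro-3-methoxy-5-(methoxycarbonyl)phenyl]acetic pivalic anhydride | COC(=O)c1cc(OC)c(F)c(CC(=O)OC(=O)C(C)(C)C)c1 | intermediate (not isolated)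
9 | methyl 3-[2-[(4R)-4-benzyl-2-oxo-1,3-oxazolidin-3-yl]-2-oxoethyl]-4-fluoro-5-methoxybenzoate | COC(=O)c1cc(OC)c(F)c(CC(=O)N2[C@H](Cc3ccccc3)COC2=O)c1 | intermediate
10 | vanillin (4-hydroxy-3-methoxybenzaldehyde) | COc1cc(C=O)ccc1O | starting material
11 | 3-methoxy-4-(methoxymethoxy)benzaldehyde | COCOc1ccc(C=O)cc1OC | intermediate
12 | methyl 3-[(Z)-2-[(4R)-4-benzyl-2-oxo-1,3-oxazolidin-3-yl]-2-[(dibutylboranyl)oxy]ethenyl]-4-fluoro-5-methoxybenzoate | COC(=O)c1cc(OC)c(F)c(/C=C(\OB(CCCC)CCCC)N2[C@H](Cc3ccccc3)COC2=O)c1 | intermediate (not isolated)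
13 | methyl 3-[(2R,3R)-1-[(4R)-4-benzyl-2-oxo-1,3-oxazolidin-3-yl]-3-[(dibutylboranyl)oxy]-3-[3-methoxy-4-(methoxymethoxy)phenyl]-1-oxopropan-2-yl]-4-fluoro-5-methoxybenzoate | COCOc1ccc([C@H](OB(CCCC)CCCC)[C@@H](c2cc(C(=O)OC)cc(OC)c2F)C(=O)N2[C@H](Cc3ccccc3)COC2=O)cc1OC | intermediate (not isolated)
14 | methyl 3-[(2R,3R)-1-[(4R)-4-benzyl-2-oxo-1,3-oxazolidin-3-yl]-3-hydroxy-3-[3-methoxy-4-(methoxymethoxy)phenyl]-1-oxopropan-2-yl]-4-fluoro-5-methoxybenzoate | COCOc1ccc([C@H](O)[C@@H](c2cc(C(=O)OC)cc(OC)c2F)C(=O)N2[C@H](Cc3ccccc3)COC2=O)cc1OC | intermediate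
15 | methyl 3-[(1R,2S)-1,3-dihydroxy-1-[3-methoxy-4-(methoxymethoxy)phenyl]propan-2-yl]-4-fluoro-5-methoxybenzoate | COCOc1ccc([C@H](O)[C@@H](c2cc(C(=O)OC)cc(OC)c2F)CO)cc1OC | intermediate
16 | methyl 4-fluoro-3-[(1R,2S)-1-hydroxy-1-[3-methoxy-4-(methoxymethoxy)phenyl]-3-(trityloxy)propan-2-yl]-5-methoxybenzoate | COCOc1ccc([C@H](O)[C@@H](c2cc(C(=O)OC)cc(OC)c2F)COC(c2ccccc2)(c2ccccc2)c2ccccc2)cc1OC | intermediate
17 | methyl (2R,3S)-7-methoxy-2-[3-methoxy-4-(methoxymethoxy)phenyl]-3-(trityloxymethyl)-2,3-dihydro-1-benzofuran-5-carboxylate | COCOc1ccc([C@@H]2Oc3c(OC)cc(C(=O)OC)cc3[C@H]2COC(c2ccccc2)(c2ccccc2)c2ccccc2)cc1OC | intermediate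
18 | [(2R,3S)-7-methoxy-2-[3-methoxy-4-(methoxymethoxy)phenyl]-3-(trityloxymethyl)-2,3-dihydro-1-benzofuran-5-yl]methanol | COCOc1ccc([C@@H]2Oc3c(OC)cc(CO)cc3[C@H]2COC(c2ccccc2)(c2ccccc2)c2ccccc2)cc1OC | intermediate
19 | (2R,3S)-7-methoxy-2-[3-methoxy-4-(methoxymethoxy)phenyl]-3-(trityloxymethyl)-2,3-dihydro-1-benzofuran-5-carbaldehyde | COCOc1ccc([C@@H]2Oc3c(OC)cc(C=O)cc3[C@H]2COC(c2ccccc2)(c2ccccc2)c2ccccc2)cc1OC | intermediate
20 | 3,5-dihydroxybenzyl alcohol | OCc1cc(O)cc(O)c1 | starting material
21 | [3,5-bis(methoxymethoxy)phenyl]methanol | COCOc1cc(CO)cc(OCOC)c1 | intermediate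
22 | 1-(bromomethyl)-3,5-bis(methoxymethoxy)benzene | COCOc1cc(CBr)cc(OCOC)c1 | intermediate
23 | diethyl {[3,5-bis(methoxymethoxy)phenyl]methyl}phosphonate | CCOP(=O)(Cc1cc(OCOC)cc(OCOC)c1)OCC | intermediate
24 | (2R,3S)-5-[(E)-2-[3,5-bis(methoxymethoxy)phenyl]ethenyl]-7-methoxy-2-[3-methoxy-4-(methoxymethoxy)phenyl]-3-(trityloxymethyl)-2,3-dihydro-1-benzofuran | COCOc1ccc([C@@H]2Oc3c(OC)cc(/C=C/c4cc(OCOC)cc(OCOC)c4)cc3[C@H]2COC(c2ccccc2)(c2ccccc2)c2ccccc2)cc1OC | intermediate
25 | gnetofuran A, 5-[(E)-2-[(2R,3S)-2-(4-hydroxy-3-methoxyphenyl)-3-(hydroxymethyl)-7-methoxy-2,3-dihydro-1-benzofuran-5-yl]ethenyl]benzene-1,3-diol | COc1cc([C@@H]2Oc3c(OC)cc(/C=C/c4cc(O)cc(O)c4)cc3[C@H]2CO)ccc1O | target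

## Step count and least certain steps

Total step count: 17. Longest linear sequence: 13 steps (1 to 25 through steps 1–5, 7–12, 16 and 17); steps 6 and 13–15 are side branches.

**Step 10 (key step).** The most likely failure is incomplete ring closure: a single para ester, opposed by the ortho methoxy donor, gives only moderate activation, so intermolecular acyl transfer from the methyl ester to the alkoxide could compete on warming.
- Fallback: set out from 16 and raise the acceptor strength before closing the ring. i-Bu2AlH would reduce the ester to (1R,2S)-2-[2-fluoro-5-(hydroxymethyl)-3-methoxyphenyl]-1-[3-methoxy-4-(methoxymethoxy)phenyl]-3-(trityloxy)propan-1-ol F1. TEMPO (cat.) with PhI(OAc)2 would oxidise the unhindered primary benzylic alcohol in preference to the hindered secondary one, giving 4-fluoro-3-[(1R,2S)-1-hydroxy-1-[3-methoxy-4-(methoxymethoxy)phenyl]-3-(trityloxy)propan-2-yl]-5-methoxybenzaldehyde F2. The para formyl group is a much stronger acceptor, so Cs2CO3 in DMF at 40–60 °C should close the ring. The sequence returns to the route at 19 with the same number of steps.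

**Step 7.** The most likely failure is erosion of diastereoselectivity or retro-aldol cleavage during work-up, because the α-hydrogen of the arylacetyl imide and of its adduct is unusually acidic and the electron-rich aldehyde reacts slowly.
- Fallback: set out from 6 and use a chlorotitanium enolate of a more labile auxiliary. Coupling of 6 with commercial (4R)-4-benzyl-1,3-thiazolidine-2-thione (carbodiimide, DMAP) would give methyl 3-[2-[(4R)-4-benzyl-2-sulfanylidene-1,3-thiazolidin-3-yl]-2-oxoethyl]-4-fluoro-5-methoxybenzoate F3. Enolisation with TiCl4 (1 equiv), i-Pr2NEt (1 equiv) and N-methylpyrrolidinone (1 equiv) in CH2Cl2 at −78 °C and addition of 11 should give the same syn adduct, methyl 3-[(2R,3R)-1-[(4R)-4-benzyl-2-sulfanylidene-1,3-thiazolidin-3-yl]-3-hydroxy-3-[3-methoxy-4-(methoxymethoxy)phenyl]-1-oxopropan-2-yl]-4-fluoro-5-methoxybenzoate F4. NaBH4 in THF–EtOH at 0 °C removes this auxiliary easily, and the sequence returns to the route at 15.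

**Step 8.** The most likely failure is competing reduction of the aryl methyl ester, or base-induced retro-aldol fragmentation while the imide is being cleaved.
- Fallback: set out from 14 and separate cleavage from reduction. LiOH with H2O2 in THF–H2O at 0 °C would hydrolyse the exocyclic imide carbonyl to (2R,3R)-2-[2-fluoro-3-methoxy-5-(methoxycarbonyl)phenyl]-3-hydroxy-3-[3-methoxy-4-(methoxymethoxy)phenyl]propanoic acid F5 and release 7. BH3·SMe2 in THF reduces a carboxylic acid much faster than an aryl ester, so the sequence should return to the route at 15.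

**Step 3.** The most likely failure is stalling of the coupling through slow transmetalation or protonation of the zinc enolate, next to an ortho fluorine and an ortho hydrogen only on one side.
- Fallback: set out from 4 and build the acetic acid by allylation and cleavage. Stille coupling with Bu3SnCH2CH=CH2 and Pd(PPh3)4 in toluene at 100 °C would give methyl 4-fluoro-3-methoxy-5-(prop-2-en-1-yl)benzoate F6. RuCl3 (cat.) with NaIO4 in MeCN–EtOAc–H2O would cleave the alkene to the acid, returning to the route at 6.

**Step 17.** The most likely failure is acid-induced ionisation of the C2–O1 bond or cationic oligomerisation of the electron-rich stilbene before all three acetals are cleaved.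
- Fallback: set out from 19 and 23, apply the acid before the stilbene exists and finish with fluoride. Aqueous HCl in MeOH–THF would convert 19 into (2R,3S)-2-(4-hydroxy-3-methoxyphenyl)-3-(hydroxymethyl)-7-methoxy-2,3-dihydro-1-benzofuran-5-carbaldehyde F7. TBSCl and imidazole in DMF would give (2R,3S)-2-[4-[tert-butyl(dimethyl)silyl]oxy-3-methoxyphenyl]-3-[[tert-butyl(dimethyl)silyl]oxymethyl]-7-methoxy-2,3-dihydro-1-benzofuran-5-carbaldehyde F8. The same acid would convert 23 into diethyl [(3,5-dihydroxyphenyl)methyl]phosphonate F9, and silylation would give diethyl {[3,5-bis[tert-butyl(dimethyl)silyl]oxyphenyl]methyl}phosphonate F10. Olefination of F8 with F10 (NaH, THF, 0 °C) should give (2R,3S)-5-[(E)-2-[3,5-bis[tert-butyl(dimethyl)silyl]oxyphenyl]ethenyl]-2-[4-[tert-butyl(dimethyl)silyl]oxy-3-methoxyphenyl]-3-[[tert-butyl(dimethyl)silyl]oxymethyl]-7-methoxy-2,3-dihydro-1-benzofuran F11. Bu4NF buffered with AcOH in THF would then remove all four silyl groups and return to the route at 25.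

## Further compounds

F1 | step 10 | (1R,2S)-2-[2-fluoro-5-(hydroxymethyl)-3-methoxyphenyl]-1-[3-methoxy-4-(methoxymethoxy)phenyl]-3-(trityloxy)propan-1-ol | COCOc1ccc([C@H](O)[C@@H](c2cc(CO)cc(OC)c2F)COC(c2ccccc2)(c2ccccc2)c2ccccc2)cc1OC
F2 | step 10 | 4-fluoro-3-[(1R,2S)-1-hydroxy-1-[3-methoxy-4-(methoxymethoxy)phenyl]-3-(trityloxy)propan-2-yl]-5-methoxybenzaldehyde | COCOc1ccc([C@H](O)[C@@H](c2cc(C=O)cc(OC)c2F)COC(c2ccccc2)(c2ccccc2)c2ccccc2)cc1OC
F3 | step 7 | methyl 3-[2-[(4R)-4-benzyl-2-sulfanylidene-1,3-thiazolidin-3-yl]-2-oxoethyl]-4-fluoro-5-methoxybenzoate | COC(=O)c1cc(OC)c(F)c(CC(=O)N2[C@H](Cc3ccccc3)CSC2=S)c1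
F4 | step 7 | methyl 3-[(2R,3R)-1-[(4R)-4-benzyl-2-sulfanylidene-1,3-thiazolidin-3-yl]-3-hydroxy-3-[3-methoxy-4-(methoxymethoxy)phenyl]-1-oxopropan-2-yl]-4-fluoro-5-methoxybenzoate | COCOc1ccc([C@H](O)[C@@H](c2cc(C(=O)OC)cc(OC)c2F)C(=O)N2[C@H](Cc3ccccc3)CSC2=S)cc1OC
F5 | step 8 | (2R,3R)-2-[2-fluoro-3-methoxy-5-(methoxycarbonyl)phenyl]-3-hydroxy-3-[3-methoxy-4-(methoxymethoxy)phenyl]propanoic acid | COCOc1ccc([C@H](O)[C@@H](c2cc(C(=O)OC)cc(OC)c2F)C(=O)O)cc1OC
F6 | step 3 | methyl 4-fluoro-3-methoxy-5-(prop-2-en-1-yl)benzoate | COC(=O)c1cc(OC)c(F)c(CC=C)c1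
F7 | step 17 | (2R,3S)-2-(4-hydroxy-3-methoxyphenyl)-3-(hydroxymethyl)-7-methoxy-2,3-dihydro-1-benzofuran-5-carbaldehyde | COc1cc([C@@H]2Oc3c(OC)cc(C=O)cc3[C@H]2CO)ccc1O
F8 | step 17 | (2R,3S)-2-[4-[tert-butyl(dimethyl)silyl]oxy-3-methoxyphenyl]-3-[[tert-butyl(dimethyl)silyl]oxymethyl]-7-methoxy-2,3-dihydro-1-benzofuran-5-carbaldehyde | COc1cc([C@@H]2Oc3c(OC)cc(C=O)cc3[C@H]2CO[Si](C)(C)C(C)(C)C)ccc1O[Si](C)(C)C(C)(C)C
F9 | step 17 | diethyl [(3,5-dihydroxyphenyl)methyl]phosphonate | CCOP(=O)(Cc1cc(O)cc(O)c1)OCC
F10 | step 17 | diethyl {[3,5-bis[tert-butyl(dimethyl)silyl]oxyphenyl]methyl}phosphonate | CCOP(=O)(Cc1cc(O[Si](C)(C)C(C)(C)C)cc(O[Si](C)(C)C(C)(C)C)c1)OCC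
F11 | step 17 | (2R,3S)-5-[(E)-2-[3,5-bis[tert-butyl(dimethyl)silyl]oxyphenyl]ethenyl]-2-[4-[tert-butyl(dimethyl)silyl]oxy-3-methoxyphenyl]-3-[[tert-butyl(dimethyl)silyl]oxymethyl]-7-methoxy-2,3-dihydro-1-benzofuran | COc1cc([C@@H]2Oc3c(OC)cc(/C=C/c4cc(O[Si](C)(C)C(C)(C)C)cc(O[Si](C)(C)C(C)(C)C)c4)cc3[C@H]2CO[Si](C)(C)C(C)(C)C)ccc1O[Si](C)(C)C(C)(C)C
A1 | alternative 1 | (2R)-6-bromo-8-methoxy-2-[3-methoxy-4-(pivaloyloxy)phenyl]chroman-4-one | COc1cc([C@H]2CC(=O)c3cc(Br)cc(OC)c3O2)ccc1OC(=O)C(C)(C)C
A2 | alternative 1 | methyl (2R,3R)-5-bromo-7-methoxy-2-[3-methoxy-4-(pivaloyloxy)phenyl]-2,3-dihydro-1-benzofuran-3-carboxylate | COc1cc([C@@H]2Oc3c(OC)cc(Br)cc3[C@H]2C(=O)OC)ccc1OC(=O)C(C)(C)C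
A3 | alternative 2 | 2-[3-iodo-5-methoxy-4-[[(1R)-1-[3-methoxy-4-(methoxymethoxy)phenyl]prop-2-en-1-yl]oxy]phenyl]-1,3-dioxolane | COCOc1ccc([C@@H](C=C)Oc2c(I)cc(C3OCCO3)cc2OC)cc1OC
A4 | alternative 2 | 2-[(2R,3S)-3-(hydroperoxymethyl)-7-methoxy-2-[3-methoxy-4-(methoxymethoxy)phenyl]-2,3-dihydro-1-benzofuran-5-yl]-1,3-dioxolane | COCOc1ccc([C@@H]2Oc3c(OC)cc(C4OCCO4)cc3[C@H]2COO)cc1OC
A5 | alternative 2 | [(2R,3S)-5-(1,3-dioxolan-2-yl)-7-methoxy-2-[3-methoxy-4-(methoxymethoxy)phenyl]-2,3-dihydro-1-benzofuran-3-yl]methanol | COCOc1ccc([C@@H]2Oc3c(OC)cc(C4OCCO4)cc3[C@H]2CO)cc1OC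
A6 | alternative 3 | methyl 3-[(2S)-1-[tert-butyl(dimethyl)silyl]oxy-3-(4-hydroxy-3-methoxyphenyl)propan-2-yl]-4-hydroxy-5-methoxybenzoate | COc1cc(C[C@H](CO[Si](C)(C)C(C)(C)C)c2cc(C(=O)OC)cc(OC)c2O)ccc1O
A7 | alternative 3 | methyl 3-[(2S)-1-[tert-butyl(dimethyl)silyl]oxy-3-(3-methoxy-4-oxocyclohexa-2,5-dien-1-ylidene)propan-2-yl]-4-hydroxy-5-methoxybenzoate | COC1=CC(=C[C@H](CO[Si](C)(C)C(C)(C)C)c2cc(C(=O)OC)cc(OC)c2O)C=CC1=O
A8 | alternative 3 | methyl (2R,3S)-3-[[tert-butyl(dimethyl)silyl]oxymethyl]-2-(4-hydroxy-3-methoxyphenyl)-7-methoxy-2,3-dihydro-1-benzofuran-5-carboxylate | COc1cc([C@@H]2Oc3c(OC)cc(C(=O)OC)cc3[C@H]2CO[Si](C)(C)C(C)(C)C)ccc1O
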